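## Retrosynthetic overview
1. The α-methylene-γ-lactone is formed last, by TEMPO oxidation of a 2-methylene-1,4-diol (C-12 OH and C-6 OH). Only removal of two silyl groups follows it.
2. The ten-membered carbocycle is formed first, by an intramolecular Nozaki–Hiyama–Kishi closure of C-5–C-6 (alkenyl bromide plus aldehyde).
3. The key union is C-9–C-10. A C8 (1E,5Z)-bromo-iodo-diene, used as its alkenyllithium, adds to a C7 aldehyde, and the alkoxide is trapped as the isobutyrate.
4. The C7 aldehyde comes from L-erythrulose (C-6 to C-9, source of C-8) and a 2-lithioallyl PMB ether (C-11 to C-13). C-7, C-9 and C-6 follow from three Felkin–Anh additions.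
5. The C8 diene comes from pent-4-yn-1-ol (carboalumination, E) and iodoethane (iodo-Wittig, Z).

Assumption: germacrane numbering (C-1 to C-15) is used for all intermediates. CIP descriptors change where priorities change, although the spatial arrangement stays the same.

## Route

Step 1
Reactants: 1 iodoethane
Product: 2 ethyltriphenylphosphonium iodide
Conditions: PPh3, toluene, 110 °C
Reagents that add atoms: triphenylphosphine, c1ccc(cc1)P(c1ccccc1)c1ccccc1
Why: SN2 quaternisation of the phosphine by a primary iodide gives the Wittig salt that carries C-10 and C-14.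

Step 2
Reactants: 3 pent-4-yn-1-ol
Product: 5 (E)-5-bromo-4-methylpent-4-en-1-ol, via alkenylalane 4 (not isolated)
Conditions: Me3Al (3 equiv), Cp2ZrCl2 (0.25 equiv), CH2Cl2, 0 °C to rt; then NBS, THF, −30 °C; aq. work-up
Reagents that add atoms: trimethylaluminium, C[Al](C)C; N-bromosuccinimide, O=C1CCC(=O)N1Br
Why: Negishi carboalumination adds Me and Al syn across the alkyne, and bromodealumination with retention fixes the E C-4=C-5 alkene.

Step 3
Reactants: 5 (E)-5-bromo-4-methylpent-4-en-1-ol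
Product: 6 (E)-5-bromo-4-methylpent-4-enal
Conditions: Dess–Martin periodinane, CH2Cl2, rt
Reagents that add atoms: none
Why: Dess–Martin oxidation stops at the aldehyde and leaves the alkenyl bromide and its geometry untouched.

Step 4
Reactants: 2 ethyltriphenylphosphonium iodide; 6 (E)-5-bromo-4-methylpent-4-enal
Product: 10 (1E,5Z)-1-bromo-6-iodo-2-methylhepta-1,5-diene, via ethylidene ylide 7 (not isolated), via iodophosphonium salt 8 (not isolated), via iodo ylide 9 (not isolated)
Conditions: n-BuLi, THF, rt; I2, −78 °C; NaN(SiMe3)2, −20 °C; then 6, −78 °C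
Reagents that add atoms: iodine, II
Why: The Stork–Zhao-type iodo-Wittig olefination of an unbranched aldehyde is Z-selective, which places I (later C-9) cis to C-2.

Step 5
Reactants: 11 2,3-dibromoprop-1-ene
Product: 12 1-{[(2-bromoprop-2-en-1-yl)oxy]methyl}-4-methoxybenzene
Conditions: 4-methoxybenzyl alcohol, NaH, Bu4NI (cat.), THF, 0 °C to rt
Reagents that add atoms: 4-methoxybenzyl alcohol, COc1ccc(CO)cc1
Why: Williamson ether synthesis displaces only the allylic bromide, so the vinylic bromide stays for lithiation.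

Step 6
Reactants: 13 L-erythrulose
Product: 14 (S)-1,3,4-tris(triethylsilyloxy)butan-2-one
Conditions: Et3SiCl (3.6 equiv), imidazole, DMF, 0 °C to rt
Reagents that add atoms: chlorotriethylsilane, CC[Si](Cl)(CC)CC
Why: Exhaustive silylation under mild base keeps the stereocentre of L-erythrulose, which becomes C-8 of the target.

Step 7
Reactants: 12 2-bromoallyl PMB ether; 14 (S)-1,3,4-tris(triethylsilyloxy)butan-2-one
Product: 17 (2S,3S)-2-{3-[(4-methoxybenzyl)oxy]prop-1-en-2-yl}-1,2,3,4-tetrakis(triethylsilyloxy)butane, via alkenyllithium 15 (not isolated), via tertiary alkoxide 16 (not isolated)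
Conditions: 12, t-BuLi (2 equiv per Br), Et2O, −78 °C; 14, −78 °C; then Et3SiOTf, −78 to 0 °C
Reagents that add atoms: triethylsilyl trifluoromethanesulfonate, CC[Si](CC)(CC)OS(=O)(=O)C(F)(F)F
Why: This is a Br/Li exchange and 1,2-addition under non-chelating polar Felkin–Anh control, with attack anti to the C-8 O-silyl group and past H-8, which sets C-7; any O-to-O silyl shift is harmless because all four oxygens end up as TES ethers.

Step 8
Reactants: 17 tetra-TES ether
Product: 18 (2R,3S)-3-{3-[(4-methoxybenzyl)oxy]prop-1-en-2-yl}-2,3,4-tris(triethylsilyloxy)butanal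
Conditions: (COCl)2 (1.2 equiv), DMSO, CH2Cl2, −78 to −45 °C; Et3N, −78 to 0 °C
Reagents that add atoms: none
Why: In this Swern oxidation run directly on the silyl ether, the chlorodimethylsulfonium ion attacks the open primary C-9 ether faster than the neopentyl C-6, secondary C-8 or tertiary C-7 ethers, and C-8 keeps its spatial arrangement.

Step 9
Reactants: 10 (1E,5Z)-1-bromo-6-iodo-2-methylhepta-1,5-diene; 18 C-9 aldehyde; 19 isobutyryl chloride
Product: 22 (7S,8S,9S,1(10)Z,4E)-5-bromo-9-isobutyryloxy-12-(4-methoxybenzyloxy)-6,7,8-tris(triethylsilyloxy)-5,6-secogermacra-1(10),4,11(13)-triene, via dienyllithium 20 (not isolated), via C-9 alkoxide 21 (not isolated)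
Conditions: 10, t-BuLi (2.0 equiv per I), Et2O, −78 °C; 18, −78 °C; then 19, −78 to 0 °C
Reagents that add atoms: none
Why: I/Li exchange outruns Br/Li exchange and keeps the Z geometry, polar Felkin–Anh addition to the α-silyloxy aldehyde gives the 8,9-anti product (9S), and acylation of the cold lithium alkoxide forestalls silyl migration.

Step 10
Reactants: 22 seco-bromide
Product: 23 (7R,8S,9S,1(10)Z,4E)-5-bromo-9-isobutyryloxy-12-(4-methoxybenzyloxy)-7,8-bis(triethylsilyloxy)-5,6-secogermacra-1(10),4,11(13)-trien-6-al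
Conditions: (COCl)2 (4 equiv), DMSO, CH2Cl2, −78 to −30 °C; Et3N
Reagents that add atoms: none
Why: A second Swern oxidation converts the only remaining primary TES ether, and the aldehyde formed has no α-hydrogen and so cannot epimerise.

Step 11
Reactants: 23 bromo aldehyde
Product: 24 (6S,7S,8S,9S,1(10)Z,4E)-9-isobutyryloxy-12-(4-methoxybenzyloxy)-7,8-bis(triethylsilyloxy)germacra-1(10),4,11(13)-trien-6-ol
Conditions: CrCl2 (15 equiv), NiCl2 (1 mol % of Cr), DMSO/THF, 2 mM, rt to 45 °C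
Reagents that add atoms: none
Why: In this intramolecular Nozaki–Hiyama–Kishi reaction the alkenyl species of trivalent chromium adds only to the aldehyde with retention of E geometry, and Felkin–Anh attack anti to the C-7 O-silyl group and past the flat C-11 vinyl group sets 6S.

Step 12
Reactants: 24 macrocyclic PMB ether
Product: 25 (6S,7S,8S,9S,1(10)Z,4E)-9-isobutyryloxy-7,8-bis(triethylsilyloxy)germacra-1(10),4,11(13)-triene-6,12-diol
Conditions: DDQ, CH2Cl2/pH 7 buffer, 0 °C
Reagents that add atoms: none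
Why: Oxidative PMB cleavage is orthogonal to the TES ethers, the ester and the alkenes, and it frees only the C-12 hydroxyl.

Step 13
Reactants: 25 6,12-diol
Product: 28 7,8-bis-O-triethylsilyl ether of the target, via hydroxy enal 26 (not isolated), via lactol 27 (not isolated)
Conditions: TEMPO (0.2 equiv), PhI(OAc)2 (3 equiv), CH2Cl2, rt
Reagents that add atoms: none
Why: TEMPO/PhI(OAc)2 oxidative lactonisation takes the primary allylic alcohol first, the enal is captured by the only free hydroxyl (C-6, since O-8 is still silylated), and the lactol is oxidised to the trans-fused α-methylene lactone.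

Step 14
Reactants: 28 bis-TES lactone
Product: 29 (6S,7R,8S,9S,1(10)Z,4E)-7,8-dihydroxy-9-isobutyryloxygermacra-1(10),4,11(13)-trien-12,6-olide
Conditions: HF·pyridine, pyridine, THF, 0 °C to rt
Reagents that add atoms: none
Why: Buffered fluoride desilylation frees the two hydroxyls without base, so the 9-ester does not migrate and no stereocentre is touched.

## Compound list
1 | iodoethane | CCI | starting material
2 | ethyltriphenylphosphonium iodide | CC[P+](c1ccccc1)(c1ccccc1)c1ccccc1.[I-] | intermediate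
3 | pent-4-yn-1-ol | C#CCCCO | starting material
4 | (E)-alkenyl(dimethyl)alane, O-aluminated | C[Al](C)/C=C(\C)CCCO[Al](C)C | intermediate
5 | (E)-5-bromo-4-methylpent-4-en-1-ol | OCCC/C(C)=C/Br | intermediate
6 | (E)-5-bromo-4-methylpent-4-enal | O=CCC/C(C)=C/Br | intermediate
7 | ethylidenetriphenylphosphorane | CC=P(c1ccccc1)(c1ccccc1)c1ccccc1 | intermediate
8 | (1-iodoethyl)triphenylphosphonium iodide | CC(I)[P+](c1ccccc1)(c1ccccc1)c1ccccc1.[I-] | intermediate
9 | (1-iodoethylidene)triphenylphosphorane | CC(I)=P(c1ccccc1)(c1ccccc1)c1ccccc1 | intermediate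
10 | (1E,5Z)-1-bromo-6-iodo-2-methylhepta-1,5-diene | Br/C=C(\C)CC/C=C(/C)I | intermediate
11 | 2,3-dibromoprop-1-ene | C=C(Br)CBr | starting material
12 | 2-bromoallyl 4-methoxybenzyl ether | C=C(Br)COCc1ccc(OC)cc1 | intermediate
13 | L-erythrulose, (S)-1,3,4-trihydroxybutan-2-one | OCC(=O)[C@@H](O)CO | starting material
14 | (S)-1,3,4-tris(triethylsilyloxy)butan-2-one | CC[Si](CC)(CC)OCC(=O)[C@@H](O[Si](CC)(CC)CC)CO[Si](CC)(CC)CC | intermediate
15 | 2-lithioallyl 4-methoxybenzyl ether | [Li]C(=C)COCc1ccc(OC)cc1 | intermediate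
16 | lithium (7S,8S) tertiary alkoxide | CC[Si](CC)(CC)OC[C@@]([O-])(C(=C)COCc1ccc(OC)cc1)[C@@H](O[Si](CC)(CC)CC)CO[Si](CC)(CC)CC.[Li+] | intermediate
17 | (2S,3S)-2-{3-[(4-methoxybenzyl)oxy]prop-1-en-2-yl}-1,2,3,4-tetrakis(triethylsilyloxy)butane | CC[Si](CC)(CC)OC[C@@](O[Si](CC)(CC)CC)(C(=C)COCc1ccc(OC)cc1)[C@@H](O[Si](CC)(CC)CC)CO[Si](CC)(CC)CC | intermediate
18 | (2R,3S)-3-{3-[(4-methoxybenzyl)oxy]prop-1-en-2-yl}-2,3,4-tris(triethylsilyloxy)butanal | CC[Si](CC)(CC)OC[C@@](O[Si](CC)(CC)CC)(C(=C)COCc1ccc(OC)cc1)[C@@H](O[Si](CC)(CC)CC)C=O | intermediate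
19 | isobutyryl chloride | CC(C)C(=O)Cl | starting material
20 | (1E,5E)-1-bromo-6-lithio-2-methylhepta-1,5-diene | Br/C=C(\C)CC/C=C(/C)[Li] | intermediate
21 | lithium (7S,8S,9S) C-9 alkoxide | CC[Si](CC)(CC)OC[C@@](O[Si](CC)(CC)CC)(C(=C)COCc1ccc(OC)cc1)[C@@H](O[Si](CC)(CC)CC)[C@@H]([O-])/C(C)=C\CC/C(C)=C/Br.[Li+] | intermediate
22 | (7S,8S,9S) seco-bromide, 9-isobutyrate, 6,7,8-tris-TES, 12-PMB | CC[Si](CC)(CC)OC[C@@](O[Si](CC)(CC)CC)(C(=C)COCc1ccc(OC)cc1)[C@@H](O[Si](CC)(CC)CC)[C@@H](OC(=O)C(C)C)/C(C)=C\CC/C(C)=C/Br | intermediate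
23 | (7R,8S,9S) seco-bromo C-6 aldehyde | O=C[C@@](O[Si](CC)(CC)CC)(C(=C)COCc1ccc(OC)cc1)[C@@H](O[Si](CC)(CC)CC)[C@@H](OC(=O)C(C)C)/C(C)=C\CC/C(C)=C/Br | intermediate
24 | (6S,7S,8S,9S) germacratrien-6-ol, 12-PMB, 7,8-bis-TES | O[C@H]2/C=C(\C)CC/C=C(/C)[C@H](OC(=O)C(C)C)[C@H](O[Si](CC)(CC)CC)[C@]2(O[Si](CC)(CC)CC)C(=C)COCc1ccc(OC)cc1 | intermediate
25 | (6S,7S,8S,9S) germacratriene-6,12-diol, 7,8-bis-TES | O[C@H]2/C=C(\C)CC/C=C(/C)[C@H](OC(=O)C(C)C)[C@H](O[Si](CC)(CC)CC)[C@]2(O[Si](CC)(CC)CC)C(=C)CO | intermediate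
26 | 6-hydroxy-12-al | O[C@H]2/C=C(\C)CC/C=C(/C)[C@H](OC(=O)C(C)C)[C@H](O[Si](CC)(CC)CC)[C@]2(O[Si](CC)(CC)CC)C(=C)C=O | intermediate
27 | 12,6-lactol (C-12 epimers) | C=C1C(O)O[C@H]2/C=C(\C)CC/C=C(/C)[C@H](OC(=O)C(C)C)[C@H](O[Si](CC)(CC)CC)[C@]12O[Si](CC)(CC)CC | intermediate
28 | 7,8-bis-O-TES ether of the target | C=C1C(=O)O[C@H]2/C=C(\C)CC/C=C(/C)[C@H](OC(=O)C(C)C)[C@H](O[Si](CC)(CC)CC)[C@]12O[Si](CC)(CC)CC | intermediate
29 | CNP0301808.4 | C=C1C(=O)O[C@H]2/C=C(\C)CC/C=C(/C)[C@H](OC(=O)C(C)C)[C@H](O)[C@]12O | target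

## Step count and risks
Total step count: 14.

Longest linear sequence: 9 steps, from 13 to 29 by steps 6–14. The line from 3 to 29 by steps 2–4 and 9–14 is equally long.

**Step 11.** The closure builds a strained ten-membered ring from a hindered aldehyde and a sluggish alkenyl bromide. The fallback closes the ring at C-1/C-10 by olefin metathesis instead, and it sets out from 6 and 18.
- Ph3P=CH2 turns 6 into (E)-1-bromo-2-methylhexa-1,5-diene F1.
- 2-Lithiopropene (from 2-bromopropene and t-BuLi) adds to 18, and trapping with 19 gives the isopropenyl isobutyrate F2.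
- Swern oxidation of the primary TES ether gives the C-6 aldehyde F3.
- F1 is lithiated with t-BuLi and added to F3 at −78 °C to give the triene alcohol F4.
- The second-generation Grubbs catalyst in dilute refluxing CH2Cl2 forms the Z C-1=C-10 alkene, and the route is rejoined at 24.

**Step 8.** The step relies on kinetic discrimination between two primary TES ethers. The fallback tells the two ends apart by protecting groups, and it sets out from 17.
- PPTS in MeOH at 0 °C removes both primary TES groups to give the 6,9-diol F5.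
- AcCl with 2,4,6-collidine at −78 °C acetylates only the open C-9 hydroxyl to give the 9-acetate F6.
- Et3SiCl with imidazole silylates the neopentyl C-6 hydroxyl to give the 6-O-TES 9-acetate F7.
- i-Bu2AlH at −78 °C removes the acetate to give the C-9 alcohol F8.
- Dess–Martin oxidation rejoins the route at 18.

**Step 7.** The risks are facial selectivity and enolisation of the acyclic ketone. The fallback lets a rigid dioxolane steer the addition, and it sets out from 13.
- 2,2-Dimethoxypropane with camphorsulfonic acid gives 3,4-O-isopropylidene-L-erythrulose F9.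
- Et3SiCl with imidazole gives its 1-O-TES ether F10.
- Alkenyllithium 15 adds anti to the ring oxygen to give the tertiary alcohol F11.
- Aqueous AcOH in THF strips the acetonide and the TES group to give the tetraol F12.
- Et3SiOTf with 2,6-lutidine rejoins the route at 17.

## Further compounds
F1 | step 11 | (E)-1-bromo-2-methylhexa-1,5-diene | C=CCC/C(C)=C/Br
F2 | step 11 | (7S,8S,9S) isopropenyl isobutyrate, 6,7,8-tris-TES, 12-PMB | CC[Si](CC)(CC)OC[C@@](O[Si](CC)(CC)CC)(C(=C)COCc1ccc(OC)cc1)[C@@H](O[Si](CC)(CC)CC)[C@@H](OC(=O)C(C)C)C(C)=C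
F3 | step 11 | (7R,8S,9S) C-6 aldehyde of F2 | O=C[C@@](O[Si](CC)(CC)CC)(C(=C)COCc1ccc(OC)cc1)[C@@H](O[Si](CC)(CC)CC)[C@@H](OC(=O)C(C)C)C(C)=C
F4 | step 11 | (6S,7S,8S,9S,4E) triene alcohol for metathesis | C=CCC/C(C)=C/[C@H](O)[C@@](O[Si](CC)(CC)CC)(C(=C)COCc1ccc(OC)cc1)[C@@H](O[Si](CC)(CC)CC)[C@@H](OC(=O)C(C)C)C(C)=C
F5 | step 8 | (7S,8S) 6,9-diol, 7,8-bis-TES | OC[C@@](O[Si](CC)(CC)CC)(C(=C)COCc1ccc(OC)cc1)[C@@H](O[Si](CC)(CC)CC)CO
F6 | step 8 | (7S,8S) 9-acetate | OC[C@@](O[Si](CC)(CC)CC)(C(=C)COCc1ccc(OC)cc1)[C@@H](O[Si](CC)(CC)CC)COC(C)=O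
F7 | step 8 | (7S,8S) 6-O-TES 9-acetate | CC[Si](CC)(CC)OC[C@@](O[Si](CC)(CC)CC)(C(=C)COCc1ccc(OC)cc1)[C@@H](O[Si](CC)(CC)CC)COC(C)=O
F8 | step 8 | (7S,8S) C-9 alcohol, 6,7,8-tris-TES | CC[Si](CC)(CC)OC[C@@](O[Si](CC)(CC)CC)(C(=C)COCc1ccc(OC)cc1)[C@@H](O[Si](CC)(CC)CC)CO
F9 | step 7 | 3,4-O-isopropylidene-L-erythrulose | OCC(=O)[C@@H]1COC(C)(C)O1
F10 | step 7 | 1-O-triethylsilyl-3,4-O-isopropylidene-L-erythrulose | CC[Si](CC)(CC)OCC(=O)[C@@H]1COC(C)(C)O1
F11 | step 7 | (7S,8S) tertiary alcohol, 8,9-acetonide | CC[Si](CC)(CC)OC[C@@](O)(C(=C)COCc1ccc(OC)cc1)[C@@H]1COC(C)(C)O1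
F12 | step 7 | (7S,8S) tetraol | OC[C@@](O)(C(=C)COCc1ccc(OC)cc1)[C@@H](O)CO
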